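## Analysis of the target

Vidalol A is a diarylmethane without any stereocentre. Ring A (C1–C6) carries the bridge carbon C7 on C1, bromine on C2 and C3, hydroxyl on C4 and C5 and hydrogen on C6; ring B (C1'–C6') carries C7 on C1', hydroxyl on C2', C4' and C6', hydrogen on C3' and bromine on C5'. The task is therefore one of constitution: three bromines and five hydroxyls must be placed on two rings of very different nucleophilicity, and C7 must be attached to exactly one carbon of a ring that, as a symmetric triol, offers three equivalent ones. Both rings are sensitive: the catechol of ring A is easily oxidised to an ortho-quinone, ring B takes up electrophiles at every free carbon, and the free hydroxyl on C4, para to C7, allows loss of the bridge as a para-quinone methide under hot base. The feature the route is built on is the pattern of ring B: oxygen on C2', C4' and C6' alternates with carbon, hydrogen and bromine on C1', C3' and C5', which is the pattern of a triacetic acid (3,5-dioxohexanoate) chain folded by one Claisen condensation. With O6' methylated and without the bromine, ring B plus C7 is a constitutional isomer of a 3-substituted 4-methoxy-6-methyl-2-pyrone, in which C2', C1', C6', C5', C4' and C3' are already joined in this order and only the ring bond C2'–C3' is replaced by a lactone C–O bond. A second helpful feature is that ring B regains a mirror plane through C1' and C4' once all three oxygens are free, so bromination at C3' or at C5' leads to the same compound. The difficulty is thus the control of number and position of substituents on a very nucleophilic ring, and the order in which rings, bromines and free phenols appear.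

## Retrosynthetic reasoning

**11 to 10.** The last bonds cut are three O–CH3 bonds: on O4 and O5 of ring A and on O6' of ring B. The ring A ethers keep the catechol away from oxidants and remove the phenol para to C7; the ring B ether is the relic of the mask that the key step needs. All three fall in one Lewis acid ether cleavage, which must leave three aryl bromides and the bridge untouched.

**10 to 9.** The C5'–Br bond is cut next. In 9 the two free ring B carbons C3' and C5' both lead to 11 after the ether cleavage, so only the number of bromines has to be controlled, not their position. Ring A, with two bromines and no free hydroxyl, does not compete. The bromine is not carried through the ring construction, because a bromine next to an enolisable ketone would not survive the base.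

**9 to 6 (key disconnection).** Ring B is opened at the bond C2'–C3'. Through its keto tautomer 8, phenol 9 is the Claisen product of the open chain 7, in which C2' is an ester carbon and C3' the methyl carbon of a methyl ketone. Reconnecting the ester carbon to the enol oxygen on C4' turns 7 into pyrone 6, so 9 and 6 are isomers. The cut is made here and not at C7–C1' because it removes the whole arene. The 1,3,5-oxygen pattern and the position of C7 then come from the ring construction itself, with no choice among equivalent ring positions and no second benzylation. The forward reaction must open the lactone with an alkoxide, move the enolate to the terminal methyl carbon and close through carbon, not oxygen.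

**6 to 5.** Two O–CH3 bonds are cut, on the pyrone oxygen (the later O6') and on O4 of ring A. The 4-hydroxy pyrone 5 cannot be used directly in the key step: its acidic hydroxyl would give a pyrone oxide that resists alkoxide addition, and an unmasked chain would rest as an unreactive diketonate. One methylation masks this position and protects ring A together.

**5 to 2 and 3.** The C7–C1' bond is cut. C1' is C3 of pyrone 3, its only nucleophilic carbon, flanked by the enol and the lactone carbonyl. Aldehyde 2 can therefore be used at its own oxidation level in a condensation followed by hydride transfer from a dihydropyridine, and after one substitution this carbon is blocked.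

**2 to 1.** The C2–Br bond of ring A is cut. Ring A comes from a vanillin-derived aldehyde; the second bromine enters para to the methoxy group, before ring B exists, so the two rings never compete for bromine.

## Alternatives that were turned down

**Alternative 1:** the textbook route cuts C7–C1' between two finished arenes. Aldehyde 2 would be O-methylated to 2,3-dibromo-4,5-dimethoxybenzaldehyde A1 and reduced to (2,3-dibromo-4,5-dimethoxyphenyl)methanol A2. The forward key step is a Friedel–Crafts benzylation of 1,3,5-trimethoxybenzene A3 by A2 with AlCl3, giving 2-(2,3-dibromo-4,5-dimethoxybenzyl)-1,3,5-trimethoxybenzene A4; ring B bromination and cleavage of five methyl ethers would follow.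
- The product A4 keeps two ring B carbons as nucleophilic as those of A3, so a second benzylation competes and A3 must be used in excess.
- The benzylic cation from A2 is destabilised inductively by the bromines on C2 and C3, so a strong Lewis acid is needed, and this also attacks aryl methyl ethers.
- From 2 it needs five steps, the same number as the chosen route, so nothing is gained in length.
- It builds no ring and is the route most chemists would draw first.

**Alternative 2:** cut the same ring B bond one oxidation level higher, with C7 as a ketone, in the manner of benzophenone biosynthesis. Methyl 2,3-dibromo-4,5-dimethoxybenzoate A5 would acylate a tri-anion of a triacetic acid ester (LiN(iPr)2) to give methyl 7-(2,3-dibromo-4,5-dimethoxyphenyl)-3,5,7-trioxoheptanoate A6. The forward key step is the Claisen closure of A6 to (2,3-dibromo-4,5-dimethoxyphenyl)(2,4,6-trihydroxyphenyl)methanone A7, followed by reduction of the diaryl ketone to the methylene group.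
- A6 can fold in two ways: Claisen attack of C6 on C1 gives A7, while aldol attack of C2 on C7 gives the biaryl methyl 2-(2,3-dibromo-4,5-dimethoxyphenyl)-4,6-dihydroxybenzoate A8; both compete with pyrone formation.
- C7 arrives at the wrong oxidation level, so two redox corrections are needed (aldehyde to ester, ketone to methylene).
- With the poly-anion chemistry this adds about three steps over the chosen route.

**Alternative 3:** build ring B from two open fragments by a Danheiser benzannulation. {[3-(2,3-Dibromo-4,5-dimethoxyphenyl)prop-1-yn-1-yl]oxy}tri(propan-2-yl)silane A9 would be heated with 3-ethoxycyclobut-2-en-1-one A10. The sequence of vinylketene formation, (2+2) cycloaddition, four-electron ring opening and six-electron ring closure would give 2-(2,3-dibromo-4,5-dimethoxybenzyl)-5-ethoxy-3-{[tri(propan-2-yl)silyl]oxy}phenol A11, with C7 between two oxygens as in ring B.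
- A9 would have to come from an arylacetic ester by an ynolate (Kowalski-type) homologation with alkyllithium reagents, which would exchange with the two aryl bromides of ring A.
- A10 is itself a reagent of several steps.
- Three differently substituted oxygens are made where the target needs three equal hydroxyls.
- The route would be at least three steps longer.

Key step: step 4

Remark: the target has no stereocentre; the exocyclic double bond of 4 has no defined geometry (both isomers give 5), and 7 is written as the (E)-enoate that the ring opening delivers, although it is expected to exist as equilibrating sodium enolates.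

## Route

Step 1
Reactants: 1 5-bromovanillin (3-bromo-4-hydroxy-5-methoxybenzaldehyde)
Product: 2 2,3-dibromo-4-hydroxy-5-methoxybenzaldehyde
Conditions: Br2 (1.1 equiv), Fe powder (cat.), NaOAc, AcOH, rt
Reagents that add atoms: bromine, BrBr
Why: Electrophilic aromatic bromination, with iron tribromide formed in the flask as Lewis acid for a ring deactivated by the formyl group and the first bromine; the ortho and para positions of the hydroxyl are occupied, so the methoxy group directs, and its para position (C2 of 1) should be taken in preference to the ortho position C6.

Step 2
Reactants: 2 2,3-dibromo-4-hydroxy-5-methoxybenzaldehyde; 3 4-hydroxy-6-methyl-2H-pyran-2-one (triacetic acid lactone)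
Product: 5 3-(2,3-dibromo-4-hydroxy-5-methoxybenzyl)-4-hydroxy-6-methyl-2H-pyran-2-one, via 3-(2,3-dibromo-4-hydroxy-5-methoxybenzylidene)-6-methyl-2H-pyran-2,4(3H)-dione 4 (not isolated)
Conditions: Hantzsch ester (diethyl 2,6-dimethyl-1,4-dihydropyridine-3,5-dicarboxylate, 1.1 equiv), L-proline (20 mol %), EtOH, rt
Reagents that add atoms: none
Why: Three-component reductive alkylation: Knoevenagel condensation of the aldehyde, through its proline iminium ion, with C3 of 3 gives arylidene 4, a strong conjugate acceptor that takes up hydride from the Hantzsch ester at the benzylic carbon. Once C3 carries the arylmethyl group it cannot condense again, and no benzylic leaving group has to be made.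

Step 3
Reactants: 5 3-(2,3-dibromo-4-hydroxy-5-methoxybenzyl)-4-hydroxy-6-methyl-2H-pyran-2-one
Product: 6 3-(2,3-dibromo-4,5-dimethoxybenzyl)-4-methoxy-6-methyl-2H-pyran-2-one
Conditions: Me2SO4 (3 equiv), K2CO3 (4 equiv), acetone, reflux
Reagents that add atoms: dimethyl sulfate, COS(=O)(=O)OC
Why: Williamson-type O-methylation of both acidic hydroxyls with a hard methylating agent; the pyrone oxide should be methylated mainly on O4 to give the 4-methoxy-2-pyrone, and the ring A phenoxide gives the aryl methyl ether. The pyrone ether is the mask for the key step, and the ring A ether removes the phenoxide that could expel the bridge carbon as a para-quinone methide under hot base.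

Step 4
Reactants: 6 3-(2,3-dibromo-4,5-dimethoxybenzyl)-4-methoxy-6-methyl-2H-pyran-2-one
Product: 9 4-(2,3-dibromo-4,5-dimethoxybenzyl)-5-methoxybenzene-1,3-diol, via methyl (2E)-2-(2,3-dibromo-4,5-dimethoxybenzyl)-3-methoxy-5-oxohex-2-enoate 7 (not isolated), via 4-(2,3-dibromo-4,5-dimethoxybenzyl)-5-methoxycyclohex-4-ene-1,3-dione 8 (not isolated)
Conditions: NaOMe (3 equiv), MeOH, 100 °C (sealed tube), argon; then 1 M HCl
Reagents that add atoms: none
Why: Proposed new method: methoxide is expected to add to the lactone carbonyl of 6 and open the ring to the enolate of keto ester 7, in which the former 6-methyl group is the methyl of a methyl ketone; proton exchange in methanol gives a small share of the terminal enolate, which attacks the ester carbonyl in an intramolecular Claisen (Dieckmann-type) condensation, expels methoxide to give enedione 8, and 8 enolises at once to the phenoxide of 9, so methoxide acts as a shuttle and the net change is the isomerisation of a pyrone into a benzene ring. The closest known reaction types are the ring opening of 4-hydroxy-6-methyl-2-pyrone by Mg(OMe)2 in MeOH to methyl 3,5-dioxohexanoate, the Dieckmann-type closure of delta-keto esters to cyclohexane-1,3-diones, and the ring transformation of 2-pyranones into benzenes by external carbanions; what is new is that the carbanion is the pyrone's own methyl group and that opening and closure run in one operation. Ring B is closed by a 6-(enolexo)-exo-trig attack that forms the C2'–C3' bond, and the cis arrangement of ester and ketone arms that this needs is inherited from the pyrone ring. No stereocentre is formed. The step needs carbon and not oxygen of the enolate to attack the ester: closure through oxygen only returns 6, which methoxide reopens, whereas closure through carbon ends in an aromatic phenoxide and cannot revert. The methyl enol ether on C6' secures the rest: it removes the acidic 1,3-diketone and 4-hydroxyl of the unmasked system, which would hold the material as an unreactive pyrone oxide or diketonate, and it leaves only one six-membered carbocyclic closure open, with no aldol alternative. Ring A is inert here, since it has no phenol, no hydrogen ortho to bromine for aryne formation and no activation for displacement of bromide by methoxide.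

Step 5
Reactants: 9 4-(2,3-dibromo-4,5-dimethoxybenzyl)-5-methoxybenzene-1,3-diol
Product: 10 4-bromo-6-(2,3-dibromo-4,5-dimethoxybenzyl)-5-methoxybenzene-1,3-diol
Conditions: NBS (1.0 equiv, slow addition), THF, −78 °C
Reagents that add atoms: N-bromosuccinimide, O=C1CCC(=O)N1Br
Why: Electrophilic aromatic bromination of the free resorcinol ring, which is far more nucleophilic than ring A; attack is expected mainly at C5', para to the C2' hydroxyl and ortho to the C4' hydroxyl, and bromination at C3' would lead to the same target after step 6. One equivalent at low temperature is used so that the deactivating effect of the first bromine can hold back the second.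

Step 6
Reactants: 10 4-bromo-6-(2,3-dibromo-4,5-dimethoxybenzyl)-5-methoxybenzene-1,3-diol
Product: 11 vidalol A, 2-bromo-4-(2,3-dibromo-4,5-dihydroxybenzyl)benzene-1,3,5-triol
Conditions: BBr3 (8 equiv), CH2Cl2, −78 °C to rt; then H2O
Reagents that add atoms: none
Why: Lewis acid cleavage of the three aryl methyl ethers by BBr3 through aryloxyboron bromides and attack of bromide on the methyl groups (SN2); aryl bromides and the diarylmethane bridge should not be touched, and hydrolysis of the borates frees the five hydroxyls.

## Compound list

1 | 5-bromovanillin (3-bromo-4-hydroxy-5-methoxybenzaldehyde) | COc1cc(C=O)cc(Br)c1O | starting material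
2 | 2,3-dibromo-4-hydroxy-5-methoxybenzaldehyde | COc1cc(C=O)c(Br)c(Br)c1O | intermediate
3 | 4-hydroxy-6-methyl-2H-pyran-2-one (triacetic acid lactone) | Cc1cc(O)cc(=O)o1 | starting material
4 | 3-(2,3-dibromo-4-hydroxy-5-methoxybenzylidene)-6-methyl-2H-pyran-2,4(3H)-dione (not isolated, geometry not defined) | CC1=CC(=O)C(=Cc2cc(OC)c(O)c(Br)c2Br)C(=O)O1 | intermediate
5 | 3-(2,3-dibromo-4-hydroxy-5-methoxybenzyl)-4-hydroxy-6-methyl-2H-pyran-2-one | Cc1cc(O)c(Cc2cc(OC)c(O)c(Br)c2Br)c(=O)o1 | intermediate
6 | 3-(2,3-dibromo-4,5-dimethoxybenzyl)-4-methoxy-6-methyl-2H-pyran-2-one | Cc1cc(OC)c(Cc2cc(OC)c(OC)c(Br)c2Br)c(=O)o1 | intermediate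
7 | methyl (2E)-2-(2,3-dibromo-4,5-dimethoxybenzyl)-3-methoxy-5-oxohex-2-enoate (not isolated, present as sodium enolate) | COC(=O)/C(Cc1cc(OC)c(OC)c(Br)c1Br)=C(/OC)CC(C)=O | intermediate
8 | 4-(2,3-dibromo-4,5-dimethoxybenzyl)-5-methoxycyclohex-4-ene-1,3-dione (not isolated) | O=C1CC(=O)CC(OC)=C1Cc1cc(OC)c(OC)c(Br)c1Br | intermediate
9 | 4-(2,3-dibromo-4,5-dimethoxybenzyl)-5-methoxybenzene-1,3-diol | COc1cc(O)cc(O)c1Cc1cc(OC)c(OC)c(Br)c1Br | intermediate
10 | 4-bromo-6-(2,3-dibromo-4,5-dimethoxybenzyl)-5-methoxybenzene-1,3-diol | COc1c(Br)c(O)cc(O)c1Cc1cc(OC)c(OC)c(Br)c1Br | intermediate
11 | vidalol A, 2-bromo-4-(2,3-dibromo-4,5-dihydroxybenzyl)benzene-1,3,5-triol | Oc1cc(Cc2c(O)cc(O)c(Br)c2O)c(Br)c(Br)c1O | target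

## Step count and least certain steps

Total step count: 6. Longest linear sequence: 6 steps (1 to 11); pyrone 3 enters as a purchased compound in step 2.

**Step 4 (key step, proposed new method).** Most likely to go wrong: methoxide may add to the conjugate position C6 of the pyrone instead of the lactone carbonyl and open the ring to a dienoate carboxylate that can no longer close. After the desired opening the chain may also rest as its delocalised enolate, so that the small share of terminal enolate reacts between molecules (aldol and Claisen oligomerisation) faster than within. Fallback with known chemistry, setting out from 2 and coming back at 9: O-methylation of 2 with MeI and K2CO3 in DMF gives 2,3-dibromo-4,5-dimethoxybenzaldehyde F1, and reduction with NaBH4 in MeOH gives (2,3-dibromo-4,5-dimethoxyphenyl)methanol F2. Friedel–Crafts benzylation of an excess of commercial 5-methoxybenzene-1,3-diol with F2 (BF3·OEt2, 1,4-dioxane, 50 °C) should then give 9 by attack of the carbon para to a hydroxyl and ortho to the methoxy group. Benzylation at the carbon between the two hydroxyls would give an isomer that steps 5 and 6 convert to 11 as well. This fallback gives up the ring construction and accepts the statistical problems of arene benzylation.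

**Step 5.** Most likely to go wrong: over-bromination, because one bromine deactivates a resorcinol only weakly, so the second free carbon may react before all of 9 is consumed; ipso attack at C1' is a minor further risk. Fallback, setting out from 9 and coming back at 11: exhaustive O-methylation with Me2SO4 and K2CO3 in acetone gives 2-(2,3-dibromo-4,5-dimethoxybenzyl)-1,3,5-trimethoxybenzene F3, in which the two free ring B carbons are equivalent. As an aryl ether it should take up only one bromine from NBS (MeCN, 0 °C) to give 2-bromo-4-(2,3-dibromo-4,5-dimethoxybenzyl)-1,3,5-trimethoxybenzene F4, and cleavage of all five ethers with BBr3 in CH2Cl2 gives 11.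

**Step 2.** Most likely to go wrong: stalled condensation, because the phenol of 2, acidified by two bromines and the formyl group, may hold the aldehyde as a poorly electrophilic phenolate. If hydride transfer to the electron-rich arylidene 4 is slow, addition of a second molecule of 3 may also compete. Fallback, setting out from 2 and 3 and coming back at 5: reduction of 2 with NaBH4 in MeOH gives 2,3-dibromo-4-(hydroxymethyl)-6-methoxyphenol F5. Heating F5 with 3 in AcOH at 80 °C should generate the para-quinone methide by loss of water, which C3 of 3 captures by conjugate addition to give 5. The C7–C1' bond is then formed without a hydride transfer that has to compete with a second addition.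

## Further compounds

F1 | step 4 | 2,3-dibromo-4,5-dimethoxybenzaldehyde | COc1cc(C=O)c(Br)c(Br)c1OC
F2 | step 4 | (2,3-dibromo-4,5-dimethoxyphenyl)methanol | COc1cc(CO)c(Br)c(Br)c1OC
F3 | step 5 | 2-(2,3-dibromo-4,5-dimethoxybenzyl)-1,3,5-trimethoxybenzene | COc1cc(OC)c(Cc2cc(OC)c(OC)c(Br)c2Br)c(OC)c1
F4 | step 5 | 2-bromo-4-(2,3-dibromo-4,5-dimethoxybenzyl)-1,3,5-trimethoxybenzene | COc1cc(OC)c(Cc2cc(OC)c(OC)c(Br)c2Br)c(OC)c1Br
F5 | step 2 | 2,3-dibromo-4-(hydroxymethyl)-6-methoxyphenol | COc1cc(CO)c(Br)c(Br)c1O
A1 | alternative 1 | 2,3-dibromo-4,5-dimethoxybenzaldehyde | COc1cc(C=O)c(Br)c(Br)c1OC
A2 | alternative 1 | (2,3-dibromo-4,5-dimethoxyphenyl)methanol | COc1cc(CO)c(Br)c(Br)c1OC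
A3 | alternative 1 | 1,3,5-trimethoxybenzene | COc1cc(OC)cc(OC)c1
A4 | alternative 1 | 2-(2,3-dibromo-4,5-dimethoxybenzyl)-1,3,5-trimethoxybenzene | COc1cc(OC)c(Cc2cc(OC)c(OC)c(Br)c2Br)c(OC)c1
A5 | alternative 2 | methyl 2,3-dibromo-4,5-dimethoxybenzoate | COC(=O)c1cc(OC)c(OC)c(Br)c1Br
A6 | alternative 2 | methyl 7-(2,3-dibromo-4,5-dimethoxyphenyl)-3,5,7-trioxoheptanoate | COC(=O)CC(=O)CC(=O)CC(=O)c1cc(OC)c(OC)c(Br)c1Br
A7 | alternative 2 | (2,3-dibromo-4,5-dimethoxyphenyl)(2,4,6-trihydroxyphenyl)methanone | O=C(c1cc(OC)c(OC)c(Br)c1Br)c1c(O)cc(O)cc1O
A8 | alternative 2 | methyl 2-(2,3-dibromo-4,5-dimethoxyphenyl)-4,6-dihydroxybenzoate | COC(=O)c1c(O)cc(O)cc1-c1cc(OC)c(OC)c(Br)c1Br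
A9 | alternative 3 | {[3-(2,3-dibromo-4,5-dimethoxyphenyl)prop-1-yn-1-yl]oxy}tri(propan-2-yl)silane | COc1cc(CC#CO[Si](C(C)C)(C(C)C)C(C)C)c(Br)c(Br)c1OC
A10 | alternative 3 | 3-ethoxycyclobut-2-en-1-one | CCOC1=CC(=O)C1
A11 | alternative 3 | 2-(2,3-dibromo-4,5-dimethoxybenzyl)-5-ethoxy-3-{[tri(propan-2-yl)silyl]oxy}phenol | CCOc1cc(O)c(Cc2cc(OC)c(OC)c(Br)c2Br)c(O[Si](C(C)C)(C(C)C)C(C)C)c1
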